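4 questions are put to one flask, whose equations and settings stand here.

    substrate → intermediate (k1 = 0.135 /s)
    first nucleophile + intermediate → target (k2 = 12700 /M/s)
    second nucleophile + intermediate → other capture product (k3 = 24500 /M/s)
    intermediate → solvolysis product (k4 = 94.6 /s)
    solid second nucleophile ⇌ second nucleophile, rate k5*(cs5 - [second nucleophile]) while solid is left; crystals form when [second nucleophile] > cs5 (cs5 = 3.3 mM, k5 = 0.177 /s)
    target ⇌ isomer of the product (K6 = 1.64, k6 = 0.0707 /s)

substrate 16 mM; first nucleophile 1.20 equiv; solid second nucleophile 1.80 equiv; time 40 s

- solid second nucleophile is a solid; its amount is given per volume of the solution
- at the start none of the solid second nucleophile is in solution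
- run time (flask): 40 s

- the target standing at 40 s, as a percentage of the substrate charged
- concentration of second nucleophile in solution at 4.0 s, in percent of saturation
- the change that raises the amount of target at 40 s, in percent of the substrate charged most ("none" if none brings more than 2 percentage points) (dusk / midnight / winter / none)
- amount of target at 40 s, in percent of the substrate charged, after midnight

- dusk: doubling the amount of first nucleophile, all else as stated
- midnight: doubling the dissolution coefficient of step 5, all else as stated
- winter: doubling the solubility in step 5, all else as stated

The intermediate is used up by solvolysis at 94.6 /s, far faster than the substrate decays at 0.135 /s, so it can be frozen at its steady state and its fate shared out by rates. Let D be the second nucleophile averaged over substrate turnover, counted as rising toward its solubility with nothing taking it. Let c be the intermediate's loss rate by second nucleophile and solvolysis together: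

D = 1.87 mM, c = 140 /s

Let B be the mean first nucleophile, which starts at its charge and falls by half of what is captured. The first way repeats x = (capture rate by first nucleophile at B) / (that rate + c):

B = 19.2 mM gives 63.4%

B = 14.1 mM gives 56.1%

B = 14.7 mM gives 57.1%

This x, the capture share (the part of the substrate charged that the first nucleophile captures), is the carried quantity.

The second way drops the mean and integrates the ratio of rates over the whole fall of the first nucleophile, with time eliminated. Substrate spent equals first nucleophile spent plus (c over the capture constant) times the logarithm of its start over its end. With the end at 10.1 mM, that sum is 16.3 mM against a charge of 16 mM, and one correction gives 56.3%. The ways differ in how they treat the first nucleophile and share D, so their closeness tests the mean and not D.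

Captured material is taken to arrive as target at the substrate's rate, with the share x held constant through the run, and to relax toward isomer at 0.114 /s, so on this estimate the target's part of it at 40 s is

F = 40.1%

Target is then x times F, 22.6% to 22.9%.

The forecast gives 22.9%, 42%, dusk and 21.6%, holding that “Doubling the first nucleophile raises its capture share far more than anything else”. The simulation gives 22.8%, 41.9%, dusk (gain 7.1 percentage points) and 22.0%.

In this flask at 40 s, target plus isomer stand at 57.0%, against x of 57.1%. In the flask with 6.4 mM of substrate, the same passes give 41.0%, 36.5%, 37.1%; times F that is 14.9%, and that flask holds target at 15.0%. The first flask is still moving at 40 s, with 0.452% of substrate left and target at 22.8%. Its x, split between target and isomer by 1.64, puts target at 21.6%, and left ten times as long that flask holds isomer at 35.6% and target at 21.7%.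

Its constants are those of an exercise; the rest is arithmetic.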